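The rate constants are invented; no experiment stands behind them.

More substrate cannot buy more target without end while the dissolved gas stands at a fixed level. Substrate makes target by joining dissolved gas, with constant 0.0826 L mol⁻¹ s⁻¹, and destroys target by joining it, with constant 0.142 L mol⁻¹ s⁻¹. Substrate stands in both rates, so it cancels from their balance.

the same everywhere: gas phase 28 mM (held); time 5.0 min

|  | substrate |
|---|---|
| blue | 0.030 M |
| amber | 0.060 M |
| violet | 0.12 M |
| ochre | 0.25 M |
| grey | 0.50 M |

* [target] at the end for blue, amber, violet, ochre, grey, in this order
* how the row runs (hardly changes / falls all the way / rises, then falls / falls, then rises / rises all the way)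

- a species is counted by the substrate in it: one side product B counts as two
- at the start none of the gas is dissolved
- "hardly changes" means that all values lie within two and a half points (for a concentration: within two and a half percent of the largest)
- run time (blue): 5.0 min

    gas phase ⇌ dissolved gas, rate k1*(csat - [dissolved gas]) (k1 = 0.00867 s⁻¹, csat = 28 mM)
    substrate + dissolved gas → target (k2 = 0.0826 L mol⁻¹ s⁻¹)
    substrate → side product A (k3 = 9.58 × 10⁻⁴ s⁻¹)
    dissolved gas → decomposed reagent (k4 = 0.00299 s⁻¹)
    substrate + target → side product B (k5 = 0.142 L mol⁻¹ s⁻¹)
    substrate ⇌ dormant form (K6 = 0.215, k6 = 0.00996 s⁻¹)

Where those two rates are equal, c(target) stands at 0.582 times c(dissolved gas); I called this number the balance ratio, and the product its ceiling.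

How much dissolved gas, then, stood in each flask? I needed the substrate first. In blue the dormant form relaxes with a half-life of 0.205 min, much shorter than the run. With the slow loss to side product A, and setting the other losses aside, I reckoned for blue and grey alike a share of 65.0 % of the charge as substrate at the end. Equating the feed from the gas phase with the losses to decomposition and to substrate gave c(dissolved gas) as 0.0183 M in blue and 0.00631 M in grey, about a third of it. The ceilings were therefore 0.0106 M in blue and 0.00367 M in grey.

Did each flask reach its ceiling? Target is destroyed in a pseudo-first-order way, with a time of one over the constant 0.142 L mol⁻¹ s⁻¹ times c(substrate). That time was 6.02 min in blue, longer than the run, and 0.361 min in grey, far shorter. So I expected blue to be still climbing, grey to sit near 0.00367 M, and the row to rise, then fall.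

The forecast gave 0.0047 M, 0.0066 M, 0.0071 M, 0.0056 M and 0.004 M, a row that rises, then falls, holding that “target settles near 0.58 times the dissolved gas level”. Its grey value stands a little above mine.

The simulation gave 0.00459 M, 0.00645 M, 0.00716 M, 0.00597 M and 0.00403 M: the row rises, then falls, turning, as read, near 0.11 M.

With the destroying step given no rate, grey ended at 0.0468 M instead of 0.00403 M. Grey held 0.00713 M of dissolved gas after 5.00 min, and the balance ratio turns that into 0.00415 M, beside the 0.00403 M of target found. In blue, with 0.0183 M of dissolved gas at the same time, the ratio gives 0.0107 M, and the target stood lower than that, at 0.00459 M.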